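**Retrosynthetic overview**

1. The target is a germacranolide: a ten-membered carbocycle (C1–C10) trans-fused at C6/C7 to an α-methylene γ-lactone (O–C6, C7, C11, C12, exocyclic C13). The strategy rests on the acyloin C1(=O)–C10(OH)(CH3) in the ten-membered ring: the C1–C10 bond is the pinacol bond between a C1 aldehyde and a C10 methyl ketone, and oxidation of the secondary C1 carbinol of the diol gives the ketol.
2. After ring closure: acetonide on the 1,10-diol, C11 methylenation (aminomethylation, then elimination), exchange of the C8 silyl ether for the isovalerate, ketal hydrolysis, C1 oxidation, C3 desilylation. C11 stays CH2 through the ring closure because an α-methylene lactone would be attacked or reduced by SmI2.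
3. Seco keto-aldehyde: the C10 methyl ketone comes from Wacker oxidation of a C8 homoallyl unit, installed by reagent-controlled allylboration of a lactone C8 aldehyde; the C1 aldehyde is unmasked last from a PMB ether.
4. γ-Lactone: Evans syn aldol of a succinate imide with a (Z)-enal, then lactonisation (the syn adduct gives the 6,7-trans lactone). The enal comes from syn-methylcupration of a γ-silyloxy ynoate whose C3 carbinol is set by catalytic asymmetric alkynylation.
5. Ring order: γ-lactone first (step 9), ten-membered carbocycle second (step 18).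

Key step: step 18

Remark: germacranolide numbering is used for all chain and ring carbons (C1–C10 ring, C11–C13 lactone carbons, C14 methyl on C10, C15 methyl on C4); PMB = 4-methoxybenzyl, TBS = tert-butyldimethylsilyl, TES = triethylsilyl.

Assumption: (S,S)-ProPhenol is taken to be the ligand enantiomer whose dinuclear zinc catalyst adds the alkynyl group to the Si face of aldehyde 3 and so gives (R)-5; the (R,R)-ligand is used in the same way if the sense proves opposite.

**Route**

Step 1
Reactants: 1 propane-1,3-diol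
Product: 2 3-[(4-methoxybenzyl)oxy]propan-1-ol
Conditions: NaH (1 equiv), PMBCl, n-Bu4NI (cat.), THF, 0 °C to rt (diol in threefold excess)
Reagents that add atoms: 4-methoxybenzyl chloride, COc1ccc(CCl)cc1
Why: Williamson etherification of the mono-alkoxide; the excess of diol should keep the bis-ether low.

Step 2
Reactants: 2 3-[(4-methoxybenzyl)oxy]propan-1-ol
Product: 3 3-[(4-methoxybenzyl)oxy]propanal
Conditions: TEMPO (cat.), PhI(OAc)2, CH2Cl2, rt
Reagents that add atoms: none
Why: Oxoammonium (TEMPO) oxidation stops at the aldehyde under non-basic conditions, so the β-alkoxy aldehyde should not eliminate.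

Step 3
Reactants: 3 3-[(4-methoxybenzyl)oxy]propanal; 4 methyl propiolate
Product: 5 methyl (R)-4-hydroxy-6-[(4-methoxybenzyl)oxy]hex-2-ynoate
Conditions: (S,S)-ProPhenol (10 mol %), Me2Zn (3 equiv), Ph3P=O (20 mol %), toluene, 4 °C, slow addition of 3
Reagents that add atoms: none
Why: ProPhenol dinuclear zinc-catalysed asymmetric alkynylation of an aldehyde; the chiral pocket should deliver the zinc alkynylide to the Si face and set C3 as R.

Step 4
Reactants: 5 methyl (R)-4-hydroxy-6-[(4-methoxybenzyl)oxy]hex-2-ynoate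
Product: 6 methyl (R)-4-[(tert-butyldimethylsilyl)oxy]-6-[(4-methoxybenzyl)oxy]hex-2-ynoate
Conditions: TBSOTf, 2,6-lutidine, CH2Cl2, −78 °C
Reagents that add atoms: tert-butyldimethylsilyl triflate, CC(C)(C)[Si](C)(C)OS(=O)(=O)C(F)(F)F
Why: Fast silylation at low temperature with a hindered base avoids base-induced isomerisation of the γ-hydroxy ynoate.

Step 5
Reactants: 6 methyl (R)-4-[(tert-butyldimethylsilyl)oxy]-6-[(4-methoxybenzyl)oxy]hex-2-ynoate
Product: 7 methyl (R,Z)-4-[(tert-butyldimethylsilyl)oxy]-6-[(4-methoxybenzyl)oxy]-3-methylhex-2-enoate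
Conditions: Me2CuLi (from CuI and MeLi), THF, −78 °C; MeOH then aq NH4Cl at −78 °C
Reagents that add atoms: lithium dimethylcuprate, [Li+].C[Cu-]C
Why: Syn-carbocupration of the ynoate (Gilman reagent) places methyl on C4 and copper on C5 on the same side, and cold protonation with retention should leave the ester cis to C3, i.e. the Z-4,5-alkene.

Step 6
Reactants: 7 methyl (R,Z)-4-[(tert-butyldimethylsilyl)oxy]-6-[(4-methoxybenzyl)oxy]-3-methylhex-2-enoate
Product: 8 (R,Z)-4-[(tert-butyldimethylsilyl)oxy]-6-[(4-methoxybenzyl)oxy]-3-methylhex-2-en-1-ol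
Conditions: i-Bu2AlH (2.2 equiv), CH2Cl2, −78 °C; aq KNaC4H4O6 work-up
Reagents that add atoms: none
Why: 1,2-Reduction of the enoate by the aluminium hydride gives the allylic alcohol without touching the alkene geometry.

Step 7
Reactants: 8 (R,Z)-4-[(tert-butyldimethylsilyl)oxy]-6-[(4-methoxybenzyl)oxy]-3-methylhex-2-en-1-ol
Product: 9 (R,Z)-4-[(tert-butyldimethylsilyl)oxy]-6-[(4-methoxybenzyl)oxy]-3-methylhex-2-enal
Conditions: MnO2 (activated, excess), CH2Cl2, rt; used at once
Reagents that add atoms: none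
Why: Neutral heterogeneous allylic oxidation should give the Z-enal without Z/E isomerisation.

Step 8
Reactants: 10 (S)-4-benzyloxazolidin-2-one; 11 methyl 4-chloro-4-oxobutanoate
Product: 12 methyl (S)-4-(4-benzyl-2-oxooxazolidin-3-yl)-4-oxobutanoate
Conditions: n-BuLi, THF, −78 °C; then 11, −78 to 0 °C
Reagents that add atoms: none
Why: N-Acylation of the lithiated oxazolidinone by the acid chloride, which is far more reactive than the methyl ester.

Step 9
Reactants: 12 methyl (S)-4-(4-benzyl-2-oxooxazolidin-3-yl)-4-oxobutanoate; 9 (R,Z)-4-[(tert-butyldimethylsilyl)oxy]-6-[(4-methoxybenzyl)oxy]-3-methylhex-2-enal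
Product: 14 trans-lactone imide (6R,7S), via syn-aldol adduct 13 (not isolated)
Conditions: n-Bu2BOTf, i-Pr2NEt, CH2Cl2, −78 to 0 °C; 9, −78 to −10 °C; pH 7 buffer, MeOH, 30% H2O2, 0 °C; then PPTS (cat.), CH2Cl2, rt
Reagents that add atoms: none
Why: Evans syn aldol: the Z-boron enolate of the imide (not of the ester) reacts through a Zimmerman–Traxler chair on the face opposite the benzyl group, which sets C7 and C6 syn, and the C6 hydroxyl then closes onto the methyl ester (5-exo-trig lactonisation) to give the 6,7-trans γ-lactone, the first ring.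

Step 10
Reactants: 14 trans-lactone imide
Product: 15 trans-lactone acid, (2R,3S)-2-alkenyl-5-oxotetrahydrofuran-3-carboxylic acid
Conditions: LiOH, 30% H2O2, THF/H2O (3:1), 0 °C; aq Na2SO3; then 1 M HCl to pH 3
Reagents that add atoms: hydrogen peroxide (as LiOOH), OO
Why: Hydroperoxide attacks the exocyclic imide carbonyl selectively, and any lactone opened by hydroxide should re-close on acidification because only the γ-lactone can form.

Step 11
Reactants: 15 trans-lactone acid
Product: 17 hydroxymethyl lactone (4R,5R), via mixed carbonic anhydride 16 (not isolated)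
Conditions: i-BuOCOCl, N-methylmorpholine, THF, −15 °C; then NaBH4, THF/H2O, −15 to 0 °C; aq citric acid quench
Reagents that add atoms: none
Why: Borohydride reduces the activated mixed anhydride within minutes while the lactone and the alkene are inert, and the cold acidic quench should prevent lactone migration to the new primary alcohol.

Step 12
Reactants: 17 hydroxymethyl lactone
Product: 18 lactone aldehyde, (2R,3S)-2-alkenyl-5-oxotetrahydrofuran-3-carbaldehyde
Conditions: Dess–Martin periodinane, NaHCO3, CH2Cl2, 0 °C to rt; used crude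
Reagents that add atoms: none
Why: Dess–Martin oxidation under buffered, non-basic conditions; C7 is epimerisable but the 6,7-trans isomer is the thermodynamically preferred one.

Step 13
Reactants: 18 lactone aldehyde
Product: 19 homoallylic alcohol (8R), (4R,5R)-4-[(R)-1-hydroxybut-3-en-1-yl]-5-alkenyldihydrofuran-2(3H)-one
Conditions: (+)-Ipc2B(allyl) (from (−)-α-pinene, salt-free), Et2O, −100 to −78 °C; pH 7 buffer, MeOH, 30% H2O2, 0 °C
Reagents that add atoms: (+)-B-allyldiisopinocampheylborane, C=CCB([C@H]1C[C@H]2C[C@@H]([C@@H]1C)C2(C)C)[C@H]1C[C@H]2C[C@@H]([C@@H]1C)C2(C)C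
Why: Brown allylboration through a chair transition state in which the isopinocampheyl groups direct allyl to the Re face of the aldehyde, which should set C8 as R under reagent control; the neutral oxidative work-up keeps the lactone on O6.

Step 14
Reactants: 19 homoallylic alcohol
Product: 20 C8 triethylsilyl ether
Conditions: TESOTf, 2,6-lutidine, CH2Cl2, −78 °C
Reagents that add atoms: triethylsilyl triflate, CC[Si](CC)(CC)OS(=O)(=O)C(F)(F)F
Why: Fast silylation of the secondary alcohol without an alkoxide, so the lactone cannot migrate.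

Step 15
Reactants: 20 C8 triethylsilyl ether
Product: 21 methyl ketone, (4S,5R)-4-[(R)-3-oxo-1-(triethylsilyloxy)butyl]-5-alkenyldihydrofuran-2(3H)-one
Conditions: PdCl2 (10 mol %), Cu(OAc)2 (20 mol %), O2 (1 atm), DMA/H2O (7:1), rt
Reagents that add atoms: water, O
Why: Tsuji–Wacker oxidation: Markovnikov hydroxypalladation of the terminal alkene by divalent palladium gives the C10 methyl ketone, the hindered trisubstituted alkene is inert, and the acetate co-catalyst keeps the medium mild enough for the silyl ethers.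

Step 16
Reactants: 21 methyl ketone
Product: 22 primary alcohol at C1
Conditions: DDQ, CH2Cl2/pH 7 buffer (10:1), 0 °C
Reagents that add atoms: none
Why: Oxidative cleavage of the electron-rich PMB ether by hydride abstraction; silyl ethers, ketone and lactone are untouched.

Step 17
Reactants: 22 primary alcohol at C1
Product: 23 seco keto-aldehyde (C1 aldehyde, C10 methyl ketone)
Conditions: Dess–Martin periodinane, NaHCO3, CH2Cl2, 0 °C to rt; short filtration, used at once
Reagents that add atoms: none
Why: Buffered Dess–Martin oxidation gives the β-silyloxy aldehyde without base, so elimination of the C3 silyloxy group is avoided.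

Step 18
Reactants: 23 seco keto-aldehyde
Product: 24 ten-membered 1,10-cis-diol lactone (1S,3R,6R,7S,8R,10R; 4Z)
Conditions: SmI2 (4 equiv, 0.02 M in THF), 23 added by syringe pump over 10 h (final 2 mM), rt; aq NaHCO3 quench
Reagents that add atoms: none
Why: SmI2 (divalent samarium) transfers one electron to the aldehyde, the more easily reduced carbonyl, and the C1 ketyl adds to the carbonyl carbon of the samarium-bound C10 ketone; a second electron transfer gives the trivalent samarium diolate, which is protonated on work-up. The closest known reaction type is the intramolecular pinacol coupling of keto-aldehydes with SmI2 or low-valent titanium to cycloalkane-1,2-diols of medium and large ring size. The ten-membered carbocycle closes by a 10-exo-trig ketyl addition, helped by the Z-4,5-alkene and the trans-fused lactone, which turn the two chain ends toward each other, and by slow addition at high dilution, which should suppress intermolecular coupling. C1: both oxygens stay on one samarium while the C–C bond forms, which should give the cis-diol (1S); this centre is removed by the later oxidation. C10: the ketyl should approach the ketone face anti to the C8 triethylsilyloxy group in the conformer with opposed C8–O and C10=O dipoles (1,3-anti induction), which gives 10R. The step needs chemoselectivity for the two carbonyls, which the substrate secures because C11 is still CH2 (an α-methylene lactone would accept the ketyl or be reduced) and because silyl ethers and the saturated lactone are inert to SmI2 in THF.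

Step 19
Reactants: 24 ten-membered 1,10-cis-diol lactone
Product: 25 1,10-acetonide
Conditions: 2-methoxypropene, PPTS (cat.), CH2Cl2, 0 °C
Reagents that add atoms: 2-methoxypropene, COC(C)=C
Why: Ketalisation of the cis-1,2-diol as the dioxolane under anhydrous mild acid, which the triethylsilyl ether should survive.

Step 20
Reactants: 25 1,10-acetonide
Product: 26 C11 dimethylaminomethyl lactone (C11 epimers)
Conditions: LiN(i-Pr)2, THF, −78 °C; then CH2=NMe2+ I−, −78 to 0 °C
Reagents that add atoms: N,N-dimethylmethyleneiminium iodide, C=[N+](C)C.[I-]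
Why: Mannich-type aminomethylation of the lactone lithium enolate with Eschenmoser's salt; the lactone is the only acidic site, no leaving group sits β to the enolate, and the C11 configuration is lost in the next step.

Step 21
Reactants: 26 C11 dimethylaminomethyl lactone
Product: 28 α-methylene lactone, via trimethylammonium iodide 27 (not isolated)
Conditions: MeI, THF, rt; then satd aq NaHCO3, CH2Cl2, rt
Reagents that add atoms: none
Why: N-Methylation followed by Hofmann-type (E1cB) elimination of trimethylamine from the β-ammonium lactone gives the exocyclic C11=C13 alkene.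

Step 22
Reactants: 28 α-methylene lactone
Product: 29 C8 alcohol
Conditions: HF·pyridine, pyridine, THF, 0 °C
Reagents that add atoms: none
Why: Buffered fluoride cleaves the triethylsilyl ether much faster than the secondary tert-butyldimethylsilyl ether and leaves the acetonide intact.

Step 23
Reactants: 29 C8 alcohol; 30 3-methylbutanoyl chloride (isovaleryl chloride)
Product: 31 C8 isovalerate
Conditions: pyridine, DMAP (cat.), CH2Cl2, 0 °C to rt
Reagents that add atoms: none
Why: DMAP-catalysed acylation of the only free hydroxyl; no alkoxide is formed, so neither lactone migration nor oxa-Michael addition is expected.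

Step 24
Reactants: 31 C8 isovalerate
Product: 32 1,10-diol
Conditions: AcOH/THF/H2O (3:1:1), 40 °C
Reagents that add atoms: none
Why: Acid hydrolysis of the dioxolane ketal under conditions that a secondary tert-butyldimethylsilyl ether, the ester and the methylene lactone should tolerate.

Step 25
Reactants: 32 1,10-diol
Product: 33 C1 ketone (α-ketol)
Conditions: IBX, DMSO, rt
Reagents that add atoms: none
Why: IBX oxidises the secondary alcohol of a 1,2-diol to the α-hydroxy ketone without glycol cleavage; the tertiary C10 hydroxyl cannot react and C3 is still silylated.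

Step 26
Reactants: 33 C1 ketone
Product: 34 target, (3R,6R,7R,8R,10R,4Z)-3,10-dihydroxy-8-(3-methylbutanoyloxy)-1-oxogermacra-4,11(13)-dien-12,6-olide
Conditions: HF·pyridine, THF, 0 °C to rt
Reagents that add atoms: none
Why: Mildly acidic fluoride desilylation avoids the retro-aldol, elimination and acyl migration that a basic fluoride source could cause in the β-hydroxy ketone.

**Compound list**

1 | propane-1,3-diol | OCCCO | starting material
2 | 3-[(4-methoxybenzyl)oxy]propan-1-ol | COc1ccc(COCCCO)cc1 | intermediate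
3 | 3-[(4-methoxybenzyl)oxy]propanal | COc1ccc(COCCC=O)cc1 | intermediate
4 | methyl propiolate | C#CC(=O)OC | starting material
5 | methyl (R)-4-hydroxy-6-[(4-methoxybenzyl)oxy]hex-2-ynoate | COc1ccc(COCC[C@@H](O)C#CC(=O)OC)cc1 | intermediate
6 | methyl (R)-4-[(tert-butyldimethylsilyl)oxy]-6-[(4-methoxybenzyl)oxy]hex-2-ynoate | COc1ccc(COCC[C@@H](O[Si](C)(C)C(C)(C)C)C#CC(=O)OC)cc1 | intermediate
7 | methyl (R,Z)-4-[(tert-butyldimethylsilyl)oxy]-6-[(4-methoxybenzyl)oxy]-3-methylhex-2-enoate | COc1ccc(COCC[C@@H](O[Si](C)(C)C(C)(C)C)/C(C)=C\C(=O)OC)cc1 | intermediate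
8 | (R,Z)-4-[(tert-butyldimethylsilyl)oxy]-6-[(4-methoxybenzyl)oxy]-3-methylhex-2-en-1-ol | COc1ccc(COCC[C@@H](O[Si](C)(C)C(C)(C)C)/C(C)=C\CO)cc1 | intermediate
9 | (R,Z)-4-[(tert-butyldimethylsilyl)oxy]-6-[(4-methoxybenzyl)oxy]-3-methylhex-2-enal | COc1ccc(COCC[C@@H](O[Si](C)(C)C(C)(C)C)/C(C)=C\C=O)cc1 | intermediate
10 | (S)-4-benzyloxazolidin-2-one | O=C1N[C@@H](Cc2ccccc2)CO1 | starting material
11 | methyl 4-chloro-4-oxobutanoate | COC(=O)CCC(Cl)=O | starting material
12 | methyl (S)-4-(4-benzyl-2-oxooxazolidin-3-yl)-4-oxobutanoate | COC(=O)CCC(=O)N1[C@@H](Cc2ccccc2)COC1=O | intermediate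
13 | syn-aldol adduct, methyl (3S,4R,5Z,7R)-3-[(S)-4-benzyl-2-oxooxazolidine-3-carbonyl]-7-[(tert-butyldimethylsilyl)oxy]-4-hydroxy-9-[(4-methoxybenzyl)oxy]-6-methylnon-5-enoate | COc1ccc(COCC[C@@H](O[Si](C)(C)C(C)(C)C)/C(C)=C\[C@@H](O)[C@H](CC(=O)OC)C(=O)N2[C@@H](Cc3ccccc3)COC2=O)cc1 | intermediate (not isolated)
14 | trans-lactone imide, (S)-4-benzyl-3-[(2R,3S)-2-{(R,Z)-3-[(tert-butyldimethylsilyl)oxy]-5-[(4-methoxybenzyl)oxy]-2-methylpent-1-en-1-yl}-5-oxotetrahydrofuran-3-carbonyl]oxazolidin-2-one | COc1ccc(COCC[C@@H](O[Si](C)(C)C(C)(C)C)/C(C)=C\[C@H]2OC(=O)C[C@@H]2C(=O)N3[C@@H](Cc4ccccc4)COC3=O)cc1 | intermediate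
15 | trans-lactone acid, (2R,3S)-2-{(R,Z)-3-[(tert-butyldimethylsilyl)oxy]-5-[(4-methoxybenzyl)oxy]-2-methylpent-1-en-1-yl}-5-oxotetrahydrofuran-3-carboxylic acid | COc1ccc(COCC[C@@H](O[Si](C)(C)C(C)(C)C)/C(C)=C\[C@H]2OC(=O)C[C@@H]2C(=O)O)cc1 | intermediate
16 | mixed carbonic anhydride of acid 15 with isobutyl hydrogen carbonate | COc1ccc(COCC[C@@H](O[Si](C)(C)C(C)(C)C)/C(C)=C\[C@H]2OC(=O)C[C@@H]2C(=O)OC(=O)OCC(C)C)cc1 | intermediate (not isolated)
17 | hydroxymethyl lactone, (4R,5R)-5-{(R,Z)-3-[(tert-butyldimethylsilyl)oxy]-5-[(4-methoxybenzyl)oxy]-2-methylpent-1-en-1-yl}-4-(hydroxymethyl)dihydrofuran-2(3H)-one | COc1ccc(COCC[C@@H](O[Si](C)(C)C(C)(C)C)/C(C)=C\[C@H]2OC(=O)C[C@@H]2CO)cc1 | intermediate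
18 | lactone aldehyde, (2R,3S)-2-{(R,Z)-3-[(tert-butyldimethylsilyl)oxy]-5-[(4-methoxybenzyl)oxy]-2-methylpent-1-en-1-yl}-5-oxotetrahydrofuran-3-carbaldehyde | COc1ccc(COCC[C@@H](O[Si](C)(C)C(C)(C)C)/C(C)=C\[C@H]2OC(=O)C[C@@H]2C=O)cc1 | intermediate
19 | homoallylic alcohol, (4R,5R)-5-{(R,Z)-3-[(tert-butyldimethylsilyl)oxy]-5-[(4-methoxybenzyl)oxy]-2-methylpent-1-en-1-yl}-4-[(R)-1-hydroxybut-3-en-1-yl]dihydrofuran-2(3H)-one | COc1ccc(COCC[C@@H](O[Si](C)(C)C(C)(C)C)/C(C)=C\[C@H]2OC(=O)C[C@@H]2[C@H](O)CC=C)cc1 | intermediate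
20 | C8 triethylsilyl ether, (4S,5R)-5-{(R,Z)-3-[(tert-butyldimethylsilyl)oxy]-5-[(4-methoxybenzyl)oxy]-2-methylpent-1-en-1-yl}-4-[(R)-1-(triethylsilyloxy)but-3-en-1-yl]dihydrofuran-2(3H)-one | COc1ccc(COCC[C@@H](O[Si](C)(C)C(C)(C)C)/C(C)=C\[C@H]2OC(=O)C[C@@H]2[C@H](O[Si](CC)(CC)CC)CC=C)cc1 | intermediate
21 | methyl ketone, (4S,5R)-5-{(R,Z)-3-[(tert-butyldimethylsilyl)oxy]-5-[(4-methoxybenzyl)oxy]-2-methylpent-1-en-1-yl}-4-[(R)-3-oxo-1-(triethylsilyloxy)butyl]dihydrofuran-2(3H)-one | COc1ccc(COCC[C@@H](O[Si](C)(C)C(C)(C)C)/C(C)=C\[C@H]2OC(=O)C[C@@H]2[C@H](O[Si](CC)(CC)CC)CC(C)=O)cc1 | intermediate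
22 | C1 alcohol, (4S,5R)-5-{(R,Z)-3-[(tert-butyldimethylsilyl)oxy]-5-hydroxy-2-methylpent-1-en-1-yl}-4-[(R)-3-oxo-1-(triethylsilyloxy)butyl]dihydrofuran-2(3H)-one | OCC[C@@H](O[Si](C)(C)C(C)(C)C)/C(C)=C\[C@H]1OC(=O)C[C@@H]1[C@H](O[Si](CC)(CC)CC)CC(C)=O | intermediate
23 | seco keto-aldehyde, (R,Z)-3-[(tert-butyldimethylsilyl)oxy]-4-methyl-5-{(2R,3S)-5-oxo-3-[(R)-3-oxo-1-(triethylsilyloxy)butyl]tetrahydrofuran-2-yl}pent-4-enal | O=CC[C@@H](O[Si](C)(C)C(C)(C)C)/C(C)=C\[C@H]1OC(=O)C[C@@H]1[C@H](O[Si](CC)(CC)CC)CC(C)=O | intermediate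
24 | (1S,3R,6R,7S,8R,10R,4Z)-3-[(tert-butyldimethylsilyl)oxy]-1,10-dihydroxy-8-(triethylsilyloxy)germacr-4-en-12,6-olide (1,10-cis-diol) | C1C(=O)O[C@@H]2/C=C(/C)[C@H](O[Si](C)(C)C(C)(C)C)C[C@H](O)[C@](C)(O)C[C@@H](O[Si](CC)(CC)CC)[C@@H]12 | intermediate
25 | 1,10-O-isopropylidene derivative (acetonide) of 24 | C1C(=O)O[C@@H]2/C=C(/C)[C@H](O[Si](C)(C)C(C)(C)C)C[C@@H]3OC(C)(C)O[C@]3(C)C[C@@H](O[Si](CC)(CC)CC)[C@@H]12 | intermediate
26 | 11-(dimethylaminomethyl) derivative of 25 (C11 epimers, centre left unspecified) | CN(C)CC1C(=O)O[C@@H]2/C=C(/C)[C@H](O[Si](C)(C)C(C)(C)C)C[C@@H]3OC(C)(C)O[C@]3(C)C[C@@H](O[Si](CC)(CC)CC)[C@@H]12 | intermediate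
27 | trimethylammonium iodide of 26 | C[N+](C)(C)CC1C(=O)O[C@@H]2/C=C(/C)[C@H](O[Si](C)(C)C(C)(C)C)C[C@@H]3OC(C)(C)O[C@]3(C)C[C@@H](O[Si](CC)(CC)CC)[C@@H]12.[I-] | intermediate (not isolated)
28 | 11(13)-methylene lactone: 1,10-acetonide, 3-O-TBS, 8-O-TES germacra-4,11(13)-dien-12,6-olide | C=C1C(=O)O[C@@H]2/C=C(/C)[C@H](O[Si](C)(C)C(C)(C)C)C[C@@H]3OC(C)(C)O[C@]3(C)C[C@@H](O[Si](CC)(CC)CC)[C@@H]12 | intermediate
29 | C8 alcohol: 1,10-acetonide, 3-O-TBS, 8-hydroxygermacra-4,11(13)-dien-12,6-olide | C=C1C(=O)O[C@@H]2/C=C(/C)[C@H](O[Si](C)(C)C(C)(C)C)C[C@@H]3OC(C)(C)O[C@]3(C)C[C@@H](O)[C@@H]12 | intermediate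
30 | 3-methylbutanoyl chloride (isovaleryl chloride) | CC(C)CC(Cl)=O | starting material
31 | C8 isovalerate: 1,10-acetonide, 3-O-TBS, 8-(3-methylbutanoyloxy)germacra-4,11(13)-dien-12,6-olide | C=C1C(=O)O[C@@H]2/C=C(/C)[C@H](O[Si](C)(C)C(C)(C)C)C[C@@H]3OC(C)(C)O[C@]3(C)C[C@@H](OC(=O)CC(C)C)[C@@H]12 | intermediate
32 | (1S,3R,6R,7R,8R,10R,4Z)-3-[(tert-butyldimethylsilyl)oxy]-1,10-dihydroxy-8-(3-methylbutanoyloxy)germacra-4,11(13)-dien-12,6-olide | C=C1C(=O)O[C@@H]2/C=C(/C)[C@H](O[Si](C)(C)C(C)(C)C)C[C@H](O)[C@](C)(O)C[C@@H](OC(=O)CC(C)C)[C@@H]12 | intermediate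
33 | (3R,6R,7R,8R,10R,4Z)-3-[(tert-butyldimethylsilyl)oxy]-10-hydroxy-8-(3-methylbutanoyloxy)-1-oxogermacra-4,11(13)-dien-12,6-olide | C=C1C(=O)O[C@@H]2/C=C(/C)[C@H](O[Si](C)(C)C(C)(C)C)CC(=O)[C@](C)(O)C[C@@H](OC(=O)CC(C)C)[C@@H]12 | intermediate
34 | (3R,6R,7R,8R,10R,4Z)-3,10-dihydroxy-8-(3-methylbutanoyloxy)-1-oxogermacra-4,11(13)-dien-12,6-olide (CNP0406522.1) | C=C1C(=O)O[C@@H]2/C=C(/C)[C@H](O)CC(=O)[C@](C)(O)C[C@@H](OC(=O)CC(C)C)[C@@H]12 | target

**Step count and risks**

Total step count: 26. Longest linear sequence: 25 steps (steps 1–7, then 9–26); step 8 is the one-step side branch.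

Steps most likely to fail:

Step 18 (key ring closure). The ring closure may lose to simple reduction of the aldehyde or to intermolecular coupling, and the ketyl may add to the wrong face of the methyl ketone, so that the C10 epimer forms. The fallback uses the C8 hydroxyl as an internal ligand instead of a silyl ether. It sets out from 23: HF·pyridine/pyridine in THF at 0 °C removes the triethylsilyl group to give the hydroxy keto-aldehyde F1. SmI2 under the same slow-addition, high-dilution conditions should then couple the carbonyls while the β-hydroxy ketone is held on trivalent samarium in a six-membered chelate. This activates the ketone toward the ketyl and exposes the face that leads to the 8,10-anti relation (10R), giving the triol F2. 2-Methoxypropene/PPTS should ketalise the cis-1,2-diol in preference to the anti-1,3-diol and give the 1,10-acetonide with free C8 hydroxyl F3. TESOTf/2,6-lutidine then returns to the route at 25.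

Step 13 (allylboration). Reagent control may be insufficient against the facial bias of the α-branched aldehyde, the aldehyde may epimerise at C7 or lose the lactone oxygen by β-elimination, and the lactone may migrate to the new C8 hydroxyl during work-up. The fallback forms the C8–C9 bond by enamine catalysis and delivers the methyl ketone directly. It sets out from 18: L-proline (30 mol %) in acetone/DMSO at rt should add the acetone enamine to the Re face of the aldehyde (Houk–List transition state) and give the β-hydroxy ketone F4 with 8R. TESCl/imidazole in DMF (the chloride avoids silyl enol ether formation at the methyl ketone) then returns to the route at 21, bypassing steps 13 to 15.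

Step 3 (asymmetric alkynylation). An unbranched, enolisable β-alkoxy aldehyde may give low enantioselectivity, may self-condense or lose 4-methoxybenzyl alcohol by β-elimination, and the sense of induction rests on the stated assumption. The fallback sets C3 by stoichiometric asymmetric reduction instead of catalytic addition. It sets out from 3: methyl propiolate lithiated with LiN(SiMe3)2 at −78 °C adds to give the racemic hydroxy ynoate F5. Dess–Martin periodinane gives the ynone ester F6. Midland reduction with B-isopinocampheyl-9-borabicyclo[3.3.1]nonane from (+)-α-pinene (the alkynyl group acts as the small group) should give the (R)-carbinol and return to the route at 5.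

Further compounds
F1 | step 18 | hydroxy keto-aldehyde, (R,Z)-3-[(tert-butyldimethylsilyl)oxy]-5-{(2R,3R)-3-[(R)-1-hydroxy-3-oxobutyl]-5-oxotetrahydrofuran-2-yl}-4-methylpent-4-enal | O=CC[C@@H](O[Si](C)(C)C(C)(C)C)/C(C)=C\[C@H]1OC(=O)C[C@@H]1[C@H](O)CC(C)=O
F2 | step 18 | 3-O-TBS-1,8,10-trihydroxygermacr-4-en-12,6-olide (1,10-cis, 8,10-anti) | C1C(=O)O[C@@H]2/C=C(/C)[C@H](O[Si](C)(C)C(C)(C)C)C[C@H](O)[C@](C)(O)C[C@@H](O)[C@@H]12
F3 | step 18 | 1,10-acetonide of F2 with free C8 hydroxyl | C1C(=O)O[C@@H]2/C=C(/C)[C@H](O[Si](C)(C)C(C)(C)C)C[C@@H]3OC(C)(C)O[C@]3(C)C[C@@H](O)[C@@H]12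
F4 | step 13 | β-hydroxy ketone, (4R,5R)-5-{(R,Z)-3-[(tert-butyldimethylsilyl)oxy]-5-[(4-methoxybenzyl)oxy]-2-methylpent-1-en-1-yl}-4-[(R)-1-hydroxy-3-oxobutyl]dihydrofuran-2(3H)-one | COc1ccc(COCC[C@@H](O[Si](C)(C)C(C)(C)C)/C(C)=C\[C@H]2OC(=O)C[C@@H]2[C@H](O)CC(C)=O)cc1
F5 | step 3 | racemic methyl 4-hydroxy-6-[(4-methoxybenzyl)oxy]hex-2-ynoate | COc1ccc(COCCC(O)C#CC(=O)OC)cc1
F6 | step 3 | methyl 6-[(4-methoxybenzyl)oxy]-4-oxohex-2-ynoate | COc1ccc(COCCC(=O)C#CC(=O)OC)cc1
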